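**Retrosynthetic overview**
1. Target 18 ⇐ (Z)-butylidenephthalide 16 (enol-lactone hydrolysis, MOM removal) ⇐ alkynyl acid 15 (5-exo-dig lactonization); the pentanoyl group is carried as a pent-1-ynyl group.
2. 15 ⇐ phenoxide of 12 + aryne 14 + CO2. The route rests on ring B: the ether oxygen (C2) and the carboxyl carbon (C1) sit on adjacent carbons, and C1 is flanked on its other side by the acyl-bearing C6. This is the pattern left when a nucleophile and an electrophile add across C1–C2 of a 3-substituted benzyne.
3. Aryne precursor 7 ⇐ 2,6-dibromo-4-methoxyphenol (retro-Brook, triflation, bromide-selective Sonogashira). Phenol 12 ⇐ olivetol (Vilsmeier–Haack, MOM protection, Dakin oxidation).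
4. Ring order: both benzene rings are bought; the only ring closure is the temporary lactone ring of 16 (step 8), opened again in step 9.

Key step: step 7

Remark on the chemistry: aryne 14 is released from the silyl triflate isomer whose triflate lies between the alkynyl and silyl groups. The isomer with silicon beside the alkyne gives the same aryne, but its alkyne would have to be coupled at a triflate flanked by SiMe3, which zerovalent palladium enters sluggishly, and on a symmetrical bis-triflate. Compound 7 instead comes in three steps from 2,6-dibromo-4-methoxyphenol, taken as purchasable (otherwise made from 4-methoxyphenol and two equivalents of bromine).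

**Route**

Step 1
Reactants: 1 2,6-dibromo-4-methoxyphenol
Product: 4 2-bromo-4-methoxy-6-(trimethylsilyl)phenol, via silyl ether 2 (not isolated), via lithium phenoxide 3 (not isolated)
Conditions: HMDS, THF, reflux, evaporate; then n-BuLi (1.0 equiv), THF, −78 °C to rt; aq NH4Cl
Reagents that add atoms: hexamethyldisilazane, C[Si](C)(C)N[Si](C)(C)C
Why: O-silylation, bromine–lithium exchange at one of the two equivalent bromides and 1,3 O-to-C silyl shift (retro-Brook rearrangement) give the C-silyl phenoxide; the second bromide survives because one equivalent of n-BuLi is used and the phenoxide formed is deactivated toward further exchange.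

Step 2
Reactants: 4 2-bromo-4-methoxy-6-(trimethylsilyl)phenol
Product: 5 2-bromo-4-methoxy-6-(trimethylsilyl)phenyl trifluoromethanesulfonate
Conditions: Tf2O, pyridine, CH2Cl2, 0 °C
Reagents that add atoms: trifluoromethanesulfonic anhydride, O=S(=O)(OS(=O)(=O)C(F)(F)F)C(F)(F)F
Why: O-sulfonylation of a phenol with triflic anhydride; 2,6-disubstituted phenols are triflated readily because the reaction takes place at the exposed oxygen.

Step 3
Reactants: 5 2-bromo-4-methoxy-6-(trimethylsilyl)phenyl trifluoromethanesulfonate; 6 1-pentyne
Product: 7 4-methoxy-2-(pent-1-yn-1-yl)-6-(trimethylsilyl)phenyl trifluoromethanesulfonate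
Conditions: PdCl2(PhCN)2 (cat.), [HP(t-Bu)3]BF4 (cat.), CuI (cat.), i-Pr2NH, 1,4-dioxane, rt, sealed vessel
Reagents that add atoms: none
Why: Sonogashira coupling with the bulky electron-rich phosphine takes aryl bromides at room temperature, whereas the triflate has two ortho substituents (one of them SiMe3) and a para methoxy group, so zerovalent palladium enters its C–O bond slowly; no fluoride is present, so the silyl triflate is not triggered.

Step 4
Reactants: 8 olivetol (5-pentylbenzene-1,3-diol)
Product: 9 2,4-dihydroxy-6-pentylbenzaldehyde
Conditions: POCl3, DMF, 0 °C to rt; then H2O, 50 °C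
Reagents that add atoms: N,N-dimethylformamide, CN(C)C=O (formyl carbon); water, O (aldehyde oxygen)
Why: Vilsmeier–Haack formylation of the resorcinol should take place ortho to one hydroxyl and para to the other (C4 of olivetol) rather than at the more crowded carbon between the two hydroxyls; hydrolysis of the iminium salt gives the aldehyde.

Step 5
Reactants: 9 2,4-dihydroxy-6-pentylbenzaldehyde
Product: 10 2,4-bis(methoxymethoxy)-6-pentylbenzaldehyde
Conditions: NaH, MOMCl, DMF, 0 °C to rt
Reagents that add atoms: chloromethyl methyl ether, COCCl
Why: Williamson-type O-alkylation of both phenoxides; NaH is used so that the hydroxyl that is hydrogen-bonded to the aldehyde is alkylated as well.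

Step 6
Reactants: 10 2,4-bis(methoxymethoxy)-6-pentylbenzaldehyde
Product: 12 2,4-bis(methoxymethoxy)-6-pentylphenol, via aryl formate 11 (not isolated)
Conditions: mCPBA, CH2Cl2, 0 °C to rt; aq Na2S2O3/NaHCO3 wash; then K2CO3 (cat.), MeOH, rt
Reagents that add atoms: meta-chloroperoxybenzoic acid, O=C(OO)c1cccc(Cl)c1
Why: Baeyer–Villiger (Dakin-type) oxidation, in which the electron-rich 2,4-dialkoxyaryl group migrates in the Criegee intermediate in preference to hydrogen; methanolysis of the resulting aryl formate frees the phenol.

Step 7
Reactants: 12 2,4-bis(methoxymethoxy)-6-pentylphenol; 7 4-methoxy-2-(pent-1-yn-1-yl)-6-(trimethylsilyl)phenyl trifluoromethanesulfonate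
Product: 15 2-[2,4-bis(methoxymethoxy)-6-pentylphenoxy]-4-methoxy-6-(pent-1-yn-1-yl)benzoic acid, via potassium phenoxide 13 (not isolated), via aryne 14 (not isolated)
Conditions: KH, THF, 0 °C; then 18-crown-6, KF, CO2 (1 atm), slow addition of 7, THF, 0 °C to rt; then cold 0.5 M HCl to pH 3
Reagents that add atoms: carbon dioxide, O=C=O
Why: Proposed new method: fluoride attacks silicon of 7 and triflate leaves, giving aryne 14; the oxygen of phenoxide 13 adds to the aryne carbon remote from the alkynyl group and the aryl anion formed next to the alkyne adds to CO2, so that the C2–O and C1–CO2 bonds of ring B are made in one operation. The closest known reactions are the KF/18-crown-6 three-component coupling of arynes with amines and CO2 to anthranilic acids and the O-arylation of hindered phenols by silylaryl triflates; a phenoxide has not been combined with CO2 in this way. No ring is closed and no stereocentre is formed. Regioselectivity is needed and rests on the sigma-withdrawing sp carbon, which by the aryne distortion model directs the nucleophile to the distal carbon and stabilises the anion beside it, helped by the bulk of the 2,6-disubstituted phenoxide; the methoxy group para to the anionic carbon opposes this only weakly. Chemoselectivity is also needed: carboxylation must outrun protonation, which is secured by a preformed phenoxide, THF in place of acetonitrile and a CO2-saturated solution, and only oxygen of 13 can arylate because its ortho and para carbons are all substituted. The alkynyl group, unlike a halide or sulfonate, cannot be expelled by the neighbouring anion and is carried on as the latent pentanoyl group.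

Step 8
Reactants: 15 2-[2,4-bis(methoxymethoxy)-6-pentylphenoxy]-4-methoxy-6-(pent-1-yn-1-yl)benzoic acid
Product: 16 (Z)-7-[2,4-bis(methoxymethoxy)-6-pentylphenoxy]-3-butylidene-5-methoxyisobenzofuran-1(3H)-one
Conditions: AgNO3 (10 mol %), DMF, rt, dark
Reagents that add atoms: none
Why: Silver-catalysed cycloisomerization of a 2-alkynylbenzoic acid, in which monovalent silver activates the alkyne and the carboxyl oxygen adds anti at the proximal alkyne carbon (5-exo-dig, the usual mode for alkyl-substituted alkynes); anti addition followed by protodemetalation sets the Z geometry of the exocyclic double bond.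

Step 9
Reactants: 16 (Z)-7-[2,4-bis(methoxymethoxy)-6-pentylphenoxy]-3-butylidene-5-methoxyisobenzofuran-1(3H)-one
Product: 18 2-(2,4-dihydroxy-6-pentylphenoxy)-4-methoxy-6-pentanoylbenzoic acid, via keto acid 17 (not isolated)
Conditions: LiOH, THF/H2O, rt; then 3 M HCl, THF, 45 °C, dilute
Reagents that add atoms: lithium hydroxide, [Li+].[OH-]; water, O
Why: Saponification opens the enol lactone to the carboxylate and an enolate that tautomerises to the butyl ketone on the benzylic carbon, and aqueous HCl then hydrolyses both methoxymethyl acetals; the phenols are freed only under acid, so that base-induced Smiles rearrangement of an ortho-hydroxy diaryl ether and air oxidation of the electron-rich ring A are avoided.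

**Compound list**
1 | 2,6-dibromo-4-methoxyphenol | COc1cc(Br)c(O)c(Br)c1 | starting material
2 | (2,6-dibromo-4-methoxyphenoxy)trimethylsilane (silyl ether) | COc1cc(Br)c(O[Si](C)(C)C)c(Br)c1 | intermediate (not isolated)
3 | lithium 2-bromo-4-methoxy-6-(trimethylsilyl)phenoxide | [Li+].COc1cc(Br)c([O-])c([Si](C)(C)C)c1 | intermediate (not isolated)
4 | 2-bromo-4-methoxy-6-(trimethylsilyl)phenol | COc1cc(Br)c(O)c([Si](C)(C)C)c1 | intermediate
5 | 2-bromo-4-methoxy-6-(trimethylsilyl)phenyl trifluoromethanesulfonate | COc1cc(Br)c(OS(=O)(=O)C(F)(F)F)c([Si](C)(C)C)c1 | intermediate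
6 | 1-pentyne | CCCC#C | starting material
7 | 4-methoxy-2-(pent-1-yn-1-yl)-6-(trimethylsilyl)phenyl trifluoromethanesulfonate | CCCC#Cc1cc(OC)cc([Si](C)(C)C)c1OS(=O)(=O)C(F)(F)F | intermediate (key-step precursor)
8 | olivetol (5-pentylbenzene-1,3-diol) | CCCCCc1cc(O)cc(O)c1 | starting material
9 | 2,4-dihydroxy-6-pentylbenzaldehyde | CCCCCc1cc(O)cc(O)c1C=O | intermediate
10 | 2,4-bis(methoxymethoxy)-6-pentylbenzaldehyde | CCCCCc1cc(OCOC)cc(OCOC)c1C=O | intermediate
11 | 2,4-bis(methoxymethoxy)-6-pentylphenyl formate (aryl formate) | CCCCCc1cc(OCOC)cc(OCOC)c1OC=O | intermediate (not isolated)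
12 | 2,4-bis(methoxymethoxy)-6-pentylphenol | CCCCCc1cc(OCOC)cc(OCOC)c1O | intermediate (key-step precursor)
13 | potassium 2,4-bis(methoxymethoxy)-6-pentylphenoxide | [K+].CCCCCc1cc(OCOC)cc(OCOC)c1[O-] | intermediate (not isolated)
14 | 5-methoxy-3-(pent-1-yn-1-yl)benzyne | CCCC#CC1=CC(OC)=CC#C1 | intermediate (not isolated)
15 | 2-[2,4-bis(methoxymethoxy)-6-pentylphenoxy]-4-methoxy-6-(pent-1-yn-1-yl)benzoic acid | CCCCCc1cc(OCOC)cc(OCOC)c1Oc1cc(OC)cc(C#CCCC)c1C(=O)O | intermediate (key-step product)
16 | (Z)-7-[2,4-bis(methoxymethoxy)-6-pentylphenoxy]-3-butylidene-5-methoxyisobenzofuran-1(3H)-one | CCC/C=C1\OC(=O)c2c(Oc3c(CCCCC)cc(OCOC)cc3OCOC)cc(OC)cc12 | intermediate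
17 | 2-[2,4-bis(methoxymethoxy)-6-pentylphenoxy]-4-methoxy-6-pentanoylbenzoic acid (keto acid) | CCCCCc1cc(OCOC)cc(OCOC)c1Oc1cc(OC)cc(C(=O)CCCC)c1C(=O)O | intermediate (not isolated)
18 | 2-(2,4-dihydroxy-6-pentylphenoxy)-4-methoxy-6-pentanoylbenzoic acid | CCCCCc1cc(O)cc(O)c1Oc1cc(OC)cc(C(=O)CCCC)c1C(=O)O | target

**Step count**
Total: 9 steps. Longest linear sequence: 6 steps (8 → 9 → 10 → 12 → 15 → 16 → 18; the branch from 1 is equally long).

**Steps most likely to fail**

Step 7 (proposed new method). Three processes may defeat it. The phenoxide may add at the aryne carbon next to the alkyne. The aryl anion may be protonated before it meets CO2. The phenoxide may be arylated through its reversibly formed carbonate, followed by acyl transfer to the aryl anion, which gives an aryl salicylate in place of the ether acid. The fallback uses known chemistry, sets out from 12 and comes back at 15. Phenol 12 is heated with purchased 2-bromo-6-fluoro-4-methoxybenzaldehyde (COc1cc(F)c(C=O)c(Br)c1) and K2CO3 in DMF. Nucleophilic aromatic substitution displaces the fluoride activated by the ortho formyl group, bromide being a far poorer leaving group in this addition–elimination, and should give 2-bromo-6-[2,4-bis(methoxymethoxy)-6-pentylphenoxy]-4-methoxybenzaldehyde F1. Sonogashira coupling of F1 with 1-pentyne 6 (PdCl2(PPh3)2, CuI, Et3N, 60 °C) should give 2-[2,4-bis(methoxymethoxy)-6-pentylphenoxy]-4-methoxy-6-(pent-1-yn-1-yl)benzaldehyde F2. Pinnick oxidation of F2 (NaClO2, NaH2PO4, 2-methyl-2-butene, t-BuOH/H2O) returns the route to 15.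

Step 3. Palladium may insert into the aryl–triflate bond in competition with the aryl–bromide bond, or the amine may cleave the triflate, giving mixtures. The fallback moves the coupling ahead of the triflation, sets out from 4 and comes back at 7. Phenol 4 is acetylated (Ac2O, pyridine, DMAP) to 2-bromo-4-methoxy-6-(trimethylsilyl)phenyl acetate F3. Sonogashira coupling of F3 with 6 (PdCl2(PPh3)2, CuI, Et3N, 60 °C), now with the bromide as the only coupling site, should give 4-methoxy-2-(pent-1-yn-1-yl)-6-(trimethylsilyl)phenyl acetate F4. Brief methanolysis (K2CO3, MeOH, 0 °C) frees 4-methoxy-2-(pent-1-yn-1-yl)-6-(trimethylsilyl)phenol F5, which is kept cold to avoid closure to a benzofuran and triflated at once (Tf2O, pyridine, CH2Cl2, 0 °C) to 7.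

Step 8. The carboxyl oxygen may attack the distal alkyne carbon (6-endo-dig), giving an isocoumarin whose hydrolysis would place the carbonyl on the wrong carbon. The fallback changes the mode of activation from electrophilic activation of the alkyne by a metal to nucleophilic activation of the carboxyl group; it sets out from 15 and comes back at 16. Acid 15 is heated with catalytic DBU in MeCN at 80 °C. The free carboxylate then adds anti to the unactivated alkyne, a metal-free closure known for 2-alkynylbenzoic acids to follow the 5-exo-dig path and give (Z)-ylidenephthalides. No new compound is made.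

**Further compounds**
F1 | step 7 | 2-bromo-6-[2,4-bis(methoxymethoxy)-6-pentylphenoxy]-4-methoxybenzaldehyde | CCCCCc1cc(OCOC)cc(OCOC)c1Oc1cc(OC)cc(Br)c1C=O
F2 | step 7 | 2-[2,4-bis(methoxymethoxy)-6-pentylphenoxy]-4-methoxy-6-(pent-1-yn-1-yl)benzaldehyde | CCCCCc1cc(OCOC)cc(OCOC)c1Oc1cc(OC)cc(C#CCCC)c1C=O
F3 | step 3 | 2-bromo-4-methoxy-6-(trimethylsilyl)phenyl acetate | COc1cc(Br)c(OC(C)=O)c([Si](C)(C)C)c1
F4 | step 3 | 4-methoxy-2-(pent-1-yn-1-yl)-6-(trimethylsilyl)phenyl acetate | CCCC#Cc1cc(OC)cc([Si](C)(C)C)c1OC(C)=O
F5 | step 3 | 4-methoxy-2-(pent-1-yn-1-yl)-6-(trimethylsilyl)phenol | CCCC#Cc1cc(OC)cc([Si](C)(C)C)c1O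
F0 | step 8 | none | none
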